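**Plan**

1. Retrosynthesis: after removal of one O‑benzyl and two silyl groups, the cyclohexanetrione ring is cut at two bonds, (side‑chain‑bearing enol carbon)–C(=O) and, on the other side of that carbon, C(=O)–CMe2. The excised two‑carbon unit (enol carbon plus one C=O) stays on the stereocentre, and the other four ring atoms, CMe2–CO–CMe2–CO, reclose to 2,2,4,4‑tetramethylcyclobutane‑1,3‑dione.
2. Enabling feature: the excised C=O lies 1,5 to the oxygen of the phenol ortho to the benzylic carbon (O–C(ar)–C(ar)–CH–C–C=O). It can therefore be carried as the carbonyl of a six‑membered aryl lactone (a dihydrocoumarin ring absent from the target), which activates the α‑CH2 and makes the phenoxide the leaving group; the dione partner is strained and non‑enolisable.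
3. Further cuts: the aryl–CH bond (asymmetric Friedel–Crafts conjugate addition of the phenol to (E)‑5‑methylhex‑2‑enal) and the aryl–C(=O) bond (Friedel–Crafts acylation of 2‑methylphloroglucinol).
4. Forward order: aryl ketone → 4‑O‑benzyl ether → C–C bond with stereocentre and lactol (pyran) ring → lactone → masking of ketone and phenol as silyl ethers → the four‑membered ring grows to the six‑membered trione while the lactone ring opens → desilylation → hydrogenolysis.
5. Stereochemistry: the single stereocentre is set in step 4 by the (S)‑diarylprolinol silyl ether catalyst; it is never α to a carbonyl group and carries no leaving group afterwards.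

Key step: step 7

Remark (assumption): step 4 is taken to follow the usual facial model of diarylprolinol silyl ether iminium ions (attack anti to the CPh2OTMS group), which maps onto the required configuration; were the sense opposite, the (R)‑catalyst would be used.

**Route**

Step 1
Reactants: 1 2‑methylbenzene‑1,3,5‑triol (2‑methylphloroglucinol); 2 3‑phenylpropanoyl chloride
Product: 3 1‑(2,4,6‑trihydroxy‑3‑methylphenyl)‑3‑phenylpropan‑1‑one
Conditions: AlCl3 (4 equiv), PhNO2/CH2Cl2, 0 °C → rt; ice/aq. HCl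
Reagents that add atoms: none
Why: Friedel–Crafts acylation of the electron‑rich arene at one of its two equivalent free positions; the acyl group then deactivates the ring towards a second acylation.

Step 2
Reactants: 3 1‑(2,4,6‑trihydroxy‑3‑methylphenyl)‑3‑phenylpropan‑1‑one
Product: 4 1‑[4‑(benzyloxy)‑2,6‑dihydroxy‑3‑methylphenyl]‑3‑phenylpropan‑1‑one
Conditions: BnBr (1.0 equiv), K2CO3 (1.05 equiv), acetone, rt
Reagents that add atoms: benzyl bromide, BrCc1ccccc1
Why: Williamson ether synthesis that should select the 4‑OH, the most acidic hydroxyl (para to the ketone) and the only one not hydrogen‑bonded to the carbonyl, so that the free ring position is left flanked by the benzyl ether and one free ortho‑OH.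

Step 3
Reactants: 5 3‑methylbutanal; 6 2‑(triphenyl‑λ5‑phosphanylidene)acetaldehyde
Product: 7 (2E)‑5‑methylhex‑2‑enal
Conditions: toluene, 80 °C; distillation
Reagents that add atoms: none
Why: Wittig olefination with a stabilised ylide, which should give the (E)‑enal.

Step 4
Reactants: 4 1‑[4‑(benzyloxy)‑2,6‑dihydroxy‑3‑methylphenyl]‑3‑phenylpropan‑1‑one; 7 (2E)‑5‑methylhex‑2‑enal
Product: 9 1‑[(4R)‑5‑(benzyloxy)‑2,7‑dihydroxy‑6‑methyl‑4‑(2‑methylpropyl)‑3,4‑dihydro‑2H‑chromen‑8‑yl]‑3‑phenylpropan‑1‑one (lactol, both C‑2 epimers), via open-chain aldehyde 8 (not isolated)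
Conditions: (S)‑α,α‑diphenylprolinol trimethylsilyl ether (20 mol %), PhCO2H (20 mol %), toluene, 0 °C → rt
Reagents that add atoms: none
Why: Iminium‑ion‑catalysed asymmetric Friedel–Crafts conjugate addition of the only free arene position to the enal, followed by hemiacetalisation with the adjacent OH; the stereocentre is set by attack on the face of the s‑trans (E)‑iminium ion anti to the CPh2OTMS group of the (S)‑catalyst.

Step 5
Reactants: 9 the lactol from step 4
Product: 10 (4R)‑5‑(benzyloxy)‑7‑hydroxy‑6‑methyl‑4‑(2‑methylpropyl)‑8‑(3‑phenylpropanoyl)‑3,4‑dihydro‑2H‑chromen‑2‑one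
Conditions: Dess–Martin periodinane (1.3 equiv), CH2Cl2, 0 °C → rt
Reagents that add atoms: none
Why: Oxidation of the lactol, which is in ring–chain equilibrium with aldehyde 8, to the lactone with a hypervalent iodine(V) reagent; the remaining phenol is deactivated by chelation to the ortho‑ketone and the stereocentre is not involved.

Step 6
Reactants: 10 the hydroxy keto lactone from step 5
Product: 11 (4R)‑5‑(benzyloxy)‑7‑[(tert‑butyldimethylsilyl)oxy]‑8‑{(1Z)‑1‑[(tert‑butyldimethylsilyl)oxy]‑3‑phenylprop‑1‑en‑1‑yl}‑6‑methyl‑4‑(2‑methylpropyl)‑3,4‑dihydro‑2H‑chromen‑2‑one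
Conditions: TBSOTf (2.5 equiv), Et3N (4 equiv), CH2Cl2, 0 °C → rt; aq. NaHCO3
Reagents that add atoms: tert‑butyldimethylsilyl trifluoromethanesulfonate, CC(C)(C)[Si](C)(C)OS(=O)(=O)C(F)(F)F
Why: Soft enolisation (silyl triflate/amine) converts the aryl ketone into its (Z)‑silyl enol ether and silylates the phenol in the same operation, so that the lactone α‑CH2 is left as the only acidic C–H for the next step; a silyl ketene acetal of the lactone, if formed, reverts on aqueous work‑up.

Step 7
Reactants: 11 the bis‑silylated lactone from step 6; 12 2,2,4,4‑tetramethylcyclobutane‑1,3‑dione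
Product: 15 2‑[(1S)‑1‑{2‑(benzyloxy)‑4‑[(tert‑butyldimethylsilyl)oxy]‑5‑{(1Z)‑1‑[(tert‑butyldimethylsilyl)oxy]‑3‑phenylprop‑1‑en‑1‑yl}‑6‑hydroxy‑3‑methylphenyl}‑3‑methylbutyl]‑3‑hydroxy‑4,4,6,6‑tetramethylcyclohex‑2‑ene‑1,5‑dione, via cyclobutanol aldol adduct 13 (not isolated), via ring-opened 3-acyl lactone 14 (not isolated)
Conditions: LiHMDS (1.05 equiv), THF, −78 °C; 12 (1.0 equiv), −78 → −30 °C; LDA (1.2 equiv), −78 → 0 °C; AcOH, then pH 5 buffer; crude product used directly
Reagents that add atoms: none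
Why: Proposed new method: the lithium enolate of the aryl lactone should add to one carbonyl of the strained, non‑enolisable dione (aldol addition), the β‑keto cyclobutanolate 13 should open by retro‑aldol cleavage of a ring C(O)–CMe2 bond (strain release, the event by which this dione is known to be cleaved by O‑, N‑ and C‑nucleophiles) and proton transfer should give the enolate of acyl lactone 14, which LDA converts into a dianion whose tertiary isopropyl‑ketone enolate attacks the lactone carbonyl (directly, or after E1cB loss of the aryloxide to an acylketene) with expulsion of the phenoxide. The closest known reaction type is the base‑induced conversion of dimethylketene dimer into the cyclohexane‑1,3,5‑trione trimer, a ring‑opening acylation followed by Claisen closure, here rerouted through a lactone enolate so that the two lactone carbons C3 and C2 are inserted into one bond of the four‑membered ring. The only ring closed is the six‑membered trione, formed by a 6‑(enolendo)‑exo‑trig Claisen (Dieckmann) acylation while the lactone ring is opened. No stereocentre is created: C3 ends as the enol carbon, and the existing C4 centre has no acidic hydrogen and is carried over unchanged. The step needs a single carbon acid and C‑ rather than O‑acylation; the first is secured by masking the ketone as its silyl enol ether and by the dione having no α‑hydrogen, the second by the reversibility of O‑acyl products in the presence of the released aryloxide and by the sink of the vinylogous‑acid enolate of the trione.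

Step 8
Reactants: 15 the ring‑expanded bis‑silyl compound from step 7
Product: 16 2‑[(1S)‑1‑{2‑(benzyloxy)‑4,6‑dihydroxy‑3‑methyl‑5‑(3‑phenylpropanoyl)phenyl}‑3‑methylbutyl]‑3‑hydroxy‑4,4,6,6‑tetramethylcyclohex‑2‑ene‑1,5‑dione
Conditions: HF·pyridine, pyridine, THF, 0 °C → rt
Reagents that add atoms: none
Why: Fluoride‑induced Si–O cleavage of the aryl silyl ether and of the silyl enol ether (which returns the ketone on protonation) under buffered conditions that should not dehydrate the phenol/trione pair.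

Step 9
Reactants: 16 the mono‑benzyl ether from step 8
Product: 17 3‑hydroxy‑4,4,6,6‑tetramethyl‑2‑[(1S)‑3‑methyl‑1‑{2,4,6‑trihydroxy‑3‑methyl‑5‑(3‑phenylpropanoyl)phenyl}butyl]cyclohex‑2‑ene‑1,5‑dione (target)
Conditions: H2 (1 atm), 10% Pd/C, EtOAc, rt
Reagents that add atoms: none
Why: Catalytic hydrogenolysis of the benzyl aryl ether under neutral conditions, under which the chelated aryl ketone, the tetrasubstituted enol and the benzylic C–C stereocentre are expected to be inert.

**Compound list**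

1 | 2‑methylbenzene‑1,3,5‑triol (2‑methylphloroglucinol) | Cc1c(O)cc(O)cc1O | starting material
2 | 3‑phenylpropanoyl chloride | O=C(Cl)CCc1ccccc1 | starting material
3 | 1‑(2,4,6‑trihydroxy‑3‑methylphenyl)‑3‑phenylpropan‑1‑one | Cc1c(O)cc(O)c(C(=O)CCc2ccccc2)c1O | intermediate
4 | 1‑[4‑(benzyloxy)‑2,6‑dihydroxy‑3‑methylphenyl]‑3‑phenylpropan‑1‑one | Cc1c(OCc2ccccc2)cc(O)c(C(=O)CCc2ccccc2)c1O | intermediate
5 | 3‑methylbutanal | CC(C)CC=O | starting material
6 | 2‑(triphenyl‑λ5‑phosphanylidene)acetaldehyde | O=CC=P(c1ccccc1)(c1ccccc1)c1ccccc1 | starting material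
7 | (2E)‑5‑methylhex‑2‑enal | CC(C)C/C=C/C=O | intermediate
8 | (3R)‑3‑[2‑(benzyloxy)‑4,6‑dihydroxy‑3‑methyl‑5‑(3‑phenylpropanoyl)phenyl]‑5‑methylhexanal (open form of 9, not isolated) | O=CC[C@@H](CC(C)C)c1c(OCc2ccccc2)c(C)c(O)c(C(=O)CCc2ccccc2)c1O | intermediate
9 | 1‑[(4R)‑5‑(benzyloxy)‑2,7‑dihydroxy‑6‑methyl‑4‑(2‑methylpropyl)‑3,4‑dihydro‑2H‑chromen‑8‑yl]‑3‑phenylpropan‑1‑one (lactol, C‑2 epimers) | OC1C[C@@H](CC(C)C)c2c(OCc3ccccc3)c(C)c(O)c(C(=O)CCc3ccccc3)c2O1 | intermediate
10 | (4R)‑5‑(benzyloxy)‑7‑hydroxy‑6‑methyl‑4‑(2‑methylpropyl)‑8‑(3‑phenylpropanoyl)‑3,4‑dihydro‑2H‑chromen‑2‑one | O=C1C[C@@H](CC(C)C)c2c(OCc3ccccc3)c(C)c(O)c(C(=O)CCc3ccccc3)c2O1 | intermediate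
11 | (4R)‑5‑(benzyloxy)‑7‑[(tert‑butyldimethylsilyl)oxy]‑8‑{(1Z)‑1‑[(tert‑butyldimethylsilyl)oxy]‑3‑phenylprop‑1‑en‑1‑yl}‑6‑methyl‑4‑(2‑methylpropyl)‑3,4‑dihydro‑2H‑chromen‑2‑one | O=C1C[C@@H](CC(C)C)c2c(OCc3ccccc3)c(C)c(O[Si](C)(C)C(C)(C)C)c(/C(O[Si](C)(C)C(C)(C)C)=C/Cc3ccccc3)c2O1 | intermediate
12 | 2,2,4,4‑tetramethylcyclobutane‑1,3‑dione | CC1(C)C(=O)C(C)(C)C1=O | starting material
13 | lactone 11 carrying a 1‑hydroxy‑2,2,4,4‑tetramethyl‑3‑oxocyclobutyl group at C‑3 (lithium alkoxide in the flask, C‑3 configuration immaterial, not isolated) | O=C1C(C2(O)C(C)(C)C(=O)C2(C)C)[C@@H](CC(C)C)c2c(OCc3ccccc3)c(C)c(O[Si](C)(C)C(C)(C)C)c(/C(O[Si](C)(C)C(C)(C)C)=C/Cc3ccccc3)c2O1 | intermediate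
14 | lactone 11 carrying a 2,2,4‑trimethyl‑3‑oxopentanoyl group at C‑3 (lithium enolate in the flask, not isolated) | O=C1C(C(=O)C(C)(C)C(=O)C(C)C)[C@@H](CC(C)C)c2c(OCc3ccccc3)c(C)c(O[Si](C)(C)C(C)(C)C)c(/C(O[Si](C)(C)C(C)(C)C)=C/Cc3ccccc3)c2O1 | intermediate
15 | 2‑[(1S)‑1‑{2‑(benzyloxy)‑4‑[(tert‑butyldimethylsilyl)oxy]‑5‑{(1Z)‑1‑[(tert‑butyldimethylsilyl)oxy]‑3‑phenylprop‑1‑en‑1‑yl}‑6‑hydroxy‑3‑methylphenyl}‑3‑methylbutyl]‑3‑hydroxy‑4,4,6,6‑tetramethylcyclohex‑2‑ene‑1,5‑dione | Cc1c(O[Si](C)(C)C(C)(C)C)c(/C(O[Si](C)(C)C(C)(C)C)=C/Cc2ccccc2)c(O)c([C@H](CC(C)C)C2=C(O)C(C)(C)C(=O)C(C)(C)C2=O)c1OCc1ccccc1 | intermediate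
16 | 2‑[(1S)‑1‑{2‑(benzyloxy)‑4,6‑dihydroxy‑3‑methyl‑5‑(3‑phenylpropanoyl)phenyl}‑3‑methylbutyl]‑3‑hydroxy‑4,4,6,6‑tetramethylcyclohex‑2‑ene‑1,5‑dione | Cc1c(O)c(C(=O)CCc2ccccc2)c(O)c([C@H](CC(C)C)C2=C(O)C(C)(C)C(=O)C(C)(C)C2=O)c1OCc1ccccc1 | intermediate
17 | 3‑hydroxy‑4,4,6,6‑tetramethyl‑2‑[(1S)‑3‑methyl‑1‑{2,4,6‑trihydroxy‑3‑methyl‑5‑(3‑phenylpropanoyl)phenyl}butyl]cyclohex‑2‑ene‑1,5‑dione | Cc1c(O)c(C(=O)CCc2ccccc2)c(O)c([C@H](CC(C)C)C2=C(O)C(C)(C)C(=O)C(C)(C)C2=O)c1O | target

**Step count and risks**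

Total steps: 9. Longest linear sequence: 8 (steps 1, 2, 4, 5, 6, 7, 8, 9).

Steps most likely to fail:

Step 7 (the step with the new method). The aldolate may be diverted into O‑acylation (a spiro‑β‑lactone or an enol lactone) instead of C–C fragmentation. The second deprotonation at the hindered isopropyl methine, or C‑acylation at a carbonyl that is already part of an enolate, may be too slow. Excess amide base could also erode the stereocentre by γ‑deprotonation of the product enolate. The fallback uses known chemistry only and sets out from 11. Lactone 11 would be reduced with DIBAL‑H (CH2Cl2, −78 °C) to the lactol F1. Separately, dione 12 would be opened with catalytic NaOMe in MeOH to methyl 2,2,4‑trimethyl‑3‑oxopentanoate F2. The lithium enolate of F2 (LDA, THF, −78 °C; the isopropyl methine is its only acidic site; 2.2 equiv, the first being consumed by the lactol OH) would add to the hydroxy‑aldehyde form of F1 in an aldol addition to give the β‑hydroxy ketone F3. Oxidation with Dess–Martin periodinane would give the 3,5‑diketo ester F4. A Dieckmann cyclisation (KOt‑Bu, THF, 0 °C), in which the singly activated CH2 attacks the non‑enolisable ester as in the classical construction of the tetramethylcyclohexanetrione ring, would bring the route back at 15.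

Step 4. The acyl‑deactivated, hydrogen‑bonded phenol may react too slowly with the iminium ion; 1,2‑addition followed by condensation to a 2H‑chromene, or poor facial selectivity, may compete. The fallback sets out from 4 and 5: a three‑component Knoevenagel/Michael/lactonisation/decarboxylation sequence with Meldrum's acid (pyridine, 80 °C) would give the racemic lactone F5 in one operation, bypassing 7, 8 and 9. Resolution on a chiral stationary phase (preparative HPLC or SFC) would deliver the (4R)‑enantiomer, at which point the route is rejoined at 10.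

Step 6. Enol silylation of the hindered, twisted ketone may remain incomplete, or the silyl enol ether may be lost by hydrolysis during isolation, so that an acidic ketone α‑CH2 re‑enters the key step. The fallback sets out from 10: O‑benzylation of the remaining phenol (BnBr, K2CO3, DMF, 50 °C) would give the bis(benzyl ether) lactone F6. The ring expansion would then be run with one additional equivalent of LiHMDS, so that the aryl ketone travels as its lithium enolate. This 2,6‑dioxygenated aryl ketone enolate is expected to be much less reactive towards the dione than the lactone enolate and is simply reprotonated on work‑up, giving the ring‑expanded bis(benzyl ether) F7. Hydrogenolysis (H2, Pd/C, EtOAc) of both benzyl ethers would then rejoin the route at 17, replacing steps 8 and 9 by one step.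

Further compounds
F1 | step 7 | (4R)‑5‑(benzyloxy)‑7‑[(tert‑butyldimethylsilyl)oxy]‑8‑{(1Z)‑1‑[(tert‑butyldimethylsilyl)oxy]‑3‑phenylprop‑1‑en‑1‑yl}‑6‑methyl‑4‑(2‑methylpropyl)‑3,4‑dihydro‑2H‑chromen‑2‑ol (lactol) | OC1C[C@@H](CC(C)C)c2c(OCc3ccccc3)c(C)c(O[Si](C)(C)C(C)(C)C)c(/C(O[Si](C)(C)C(C)(C)C)=C/Cc3ccccc3)c2O1
F2 | step 7 | methyl 2,2,4‑trimethyl‑3‑oxopentanoate | COC(=O)C(C)(C)C(=O)C(C)C
F3 | step 7 | methyl (7R)‑7‑{2‑(benzyloxy)‑4‑[(tert‑butyldimethylsilyl)oxy]‑5‑{(1Z)‑1‑[(tert‑butyldimethylsilyl)oxy]‑3‑phenylprop‑1‑en‑1‑yl}‑6‑hydroxy‑3‑methylphenyl}‑5‑hydroxy‑2,2,4,4,9‑pentamethyl‑3‑oxodecanoate | COC(=O)C(C)(C)C(=O)C(C)(C)C(O)C[C@@H](CC(C)C)c1c(OCc2ccccc2)c(C)c(O[Si](C)(C)C(C)(C)C)c(/C(O[Si](C)(C)C(C)(C)C)=C/Cc2ccccc2)c1O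
F4 | step 7 | methyl (7R)‑7‑{2‑(benzyloxy)‑4‑[(tert‑butyldimethylsilyl)oxy]‑5‑{(1Z)‑1‑[(tert‑butyldimethylsilyl)oxy]‑3‑phenylprop‑1‑en‑1‑yl}‑6‑hydroxy‑3‑methylphenyl}‑2,2,4,4,9‑pentamethyl‑3,5‑dioxodecanoate | COC(=O)C(C)(C)C(=O)C(C)(C)C(=O)C[C@@H](CC(C)C)c1c(OCc2ccccc2)c(C)c(O[Si](C)(C)C(C)(C)C)c(/C(O[Si](C)(C)C(C)(C)C)=C/Cc2ccccc2)c1O
F5 | step 4 | rac‑5‑(benzyloxy)‑7‑hydroxy‑6‑methyl‑4‑(2‑methylpropyl)‑8‑(3‑phenylpropanoyl)‑3,4‑dihydro‑2H‑chromen‑2‑one | O=C1CC(CC(C)C)c2c(OCc3ccccc3)c(C)c(O)c(C(=O)CCc3ccccc3)c2O1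
F6 | step 6 | (4R)‑5,7‑bis(benzyloxy)‑6‑methyl‑4‑(2‑methylpropyl)‑8‑(3‑phenylpropanoyl)‑3,4‑dihydro‑2H‑chromen‑2‑one | O=C1C[C@@H](CC(C)C)c2c(OCc3ccccc3)c(C)c(OCc3ccccc3)c(C(=O)CCc3ccccc3)c2O1
F7 | step 6 | 2‑[(1S)‑1‑{2,4‑bis(benzyloxy)‑6‑hydroxy‑3‑methyl‑5‑(3‑phenylpropanoyl)phenyl}‑3‑methylbutyl]‑3‑hydroxy‑4,4,6,6‑tetramethylcyclohex‑2‑ene‑1,5‑dione | Cc1c(OCc2ccccc2)c(C(=O)CCc2ccccc2)c(O)c([C@H](CC(C)C)C2=C(O)C(C)(C)C(=O)C(C)(C)C2=O)c1OCc1ccccc1
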